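**Retrosynthetic overview**
- The target is liberated from a crystalline chiral ammonium salt. C2 is a hemiketal that epimerises through the ring-opened 1,3-diketone, so it is fixed last, by crystallization-induced asymmetric transformation.
- The racemic acid comes from hydrogenolysis of a tri-O-benzyl precursor.
- Key disconnection C3–C4: the formyl C–H of 2-heptyl-4,6-dihydroxybenzaldehyde serves as an acyl anion equivalent (acyl–rhodium). It is joined to an α-keto sulfoxonium ylide that reacts as an electrophilic α-keto carbene (enolonium equivalent).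
- The ylide comes from orsellinic acid (benzylation, lateral lithiation/methoxycarbonylation, ylide acylation); the aldehyde comes from 5-heptylresorcinol (Vilsmeier–Haack).
- Ring order: both benzene rings are bought. The only ring made is the pyranone ring, closed by hemiketalization right after the key C–C bond forms.

The amine enantiomer that gives the less soluble salt with the wanted (2R)-acid is chosen by trial.

**Step 1**
Reactants: 1 5-heptylbenzene-1,3-diol
Product: 3 2-heptyl-4,6-dihydroxybenzaldehyde, via aryl iminium chloride 2 (not isolated)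
Conditions: POCl3 (1.5 equiv), DMF, 0 → 20 °C; then H2O, 50 °C
Reagents that add atoms: N,N-dimethylformamide, CN(C)C=O (formyl carbon); water, O (carbonyl oxygen)
Why: Vilsmeier–Haack formylation goes para to one hydroxyl and ortho to the other (as with orcinol and olivetol) rather than at the hindered carbon between the two hydroxyls; no stereocenter.

**Step 2**
Reactants: 4 2,4-dihydroxy-6-methylbenzoic acid (orsellinic acid)
Product: 5 benzyl 2,4-bis(benzyloxy)-6-methylbenzoate
Conditions: BnBr (3.3 equiv), K2CO3 (4 equiv), DMF, 60 °C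
Reagents that add atoms: benzyl bromide, BrCc1ccccc1
Why: Exhaustive Williamson-type O-benzylation; the carboxylate is alkylated first, which also prevents decarboxylation, and all three groups later leave together by hydrogenolysis.

**Step 3**
Reactants: 5 benzyl 2,4-bis(benzyloxy)-6-methylbenzoate
Product: 8 benzyl 2,4-bis(benzyloxy)-6-(2-methoxy-2-oxoethyl)benzoate, via benzylic organolithium 6 (not isolated), via lithium ester enolate 7 (not isolated)
Conditions: LiN(iPr)2 (2.2 equiv), THF, −78 °C; (MeO)2CO (1.5 equiv), −78 → −40 °C; 1 M HCl quench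
Reagents that add atoms: dimethyl carbonate, COC(=O)OC
Why: Lateral lithiation of an ortho-toluate followed by C-acylation with dimethyl carbonate; the second equivalent of amide base takes up the acidic arylacetate proton so the product cannot quench the benzylic anion.

**Step 4**
Reactants: 8 benzyl 2,4-bis(benzyloxy)-6-(2-methoxy-2-oxoethyl)benzoate
Product: 9 benzyl 2,4-bis(benzyloxy)-6-{3-[dimethyl(oxo)-λ6-sulfanylidene]-2-oxopropyl}benzoate
Conditions: Me3S(O)I (3 equiv), KOtBu (3 equiv), THF, reflux 2 h; then 8, 20 → 60 °C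
Reagents that add atoms: trimethylsulfoxonium iodide, C[S+](C)(C)=O.[I-], delivered as dimethylsulfoxonium methylide, C=S(C)(C)=O
Why: Acylation of the Corey–Chaykovsky sulfoxonium methylide by the unhindered aliphatic methyl ester gives the stabilised β-keto sulfoxonium ylide, while the di-ortho-substituted benzyl benzoate is too hindered to react.

**Step 5 (key step)**
Reactants: 3 2-heptyl-4,6-dihydroxybenzaldehyde; 9 benzyl 2,4-bis(benzyloxy)-6-{3-[dimethyl(oxo)-λ6-sulfanylidene]-2-oxopropyl}benzoate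
Product: 11 rac-benzyl 2,4-bis(benzyloxy)-6-[(5-heptyl-2,7-dihydroxy-4-oxo-3,4-dihydro-2H-chromen-2-yl)methyl]benzoate, via open-chain 1,3-diketone 10 (not isolated)
Conditions: [Cp*RhCl2]2 (4 mol %), AgSbF6 (16 mol %), NaOAc (30 mol %), DCE, 60 °C, Ar; no added acid, neutral work-up
Reagents that add atoms: none
Why: Proposed new method: phenoxide-directed aldehydic C–H rhodation of 3 gives a nucleophilic five-membered acyl–rhodium (acyl anion equivalent), 9 binds and loses DMSO to give an electrophilic α-keto rhodium carbene (enolonium equivalent), migratory insertion forms C3–C4 and protodemetalation releases diketone 10, whose ortho-phenol adds to the C2 ketone to give hemiketal 11 as a racemate (C2 is set in step 6); the closest known reaction type is the Cp*-rhodium-catalysed annulation of salicylaldehydes with sulfoxonium ylides to chromones, run here acetate-buffered and without added acid so that the final dehydration does not occur.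

**Step 6**
Reactants: 11 rac-benzyl 2,4-bis(benzyloxy)-6-[(5-heptyl-2,7-dihydroxy-4-oxo-3,4-dihydro-2H-chromen-2-yl)methyl]benzoate
Product: 13 N,N-dimethyl-1-phenylethan-1-aminium 2-{[(2R)-5-heptyl-2,7-dihydroxy-4-oxo-3,4-dihydro-2H-chromen-2-yl]methyl}-4,6-dihydroxybenzoate, via racemic free acid 12 (not isolated)
Conditions: H2 (1 atm), 10% Pd/C, EtOAc, 20 °C; filter; PhCH(Me)NMe2 (1.0 equiv, enantiomer chosen for the C2 configuration of 13), EtOAc/heptane, seeded slurry 40 → 5 °C, 48 h; filter crystals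
Reagents that add atoms: N,N-dimethyl-1-phenylethylamine, CC(N(C)C)c1ccccc1
Why: Proposed new method: after standard hydrogenolysis of the three O-benzyl groups, C2 epimerises in solution through the ring-opened 1,3-diketone (amine-buffered ring–chain tautomerism) while the less soluble (2R)-acid·amine salt crystallises, so the whole batch is funnelled into the (2R) configuration; the closest known reaction type is crystallization-induced diastereomer transformation of epimerisable acids as chiral ammonium salts, and a tertiary amine is used so that no enaminone can form with the open diketone.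

**Step 7**
Reactants: 13 N,N-dimethyl-1-phenylethan-1-aminium 2-{[(2R)-5-heptyl-2,7-dihydroxy-4-oxo-3,4-dihydro-2H-chromen-2-yl]methyl}-4,6-dihydroxybenzoate
Product: 14 2-{[(2R)-5-heptyl-2,7-dihydroxy-4-oxo-3,4-dihydro-2H-chromen-2-yl]methyl}-4,6-dihydroxybenzoic acid
Conditions: EtOAc / 0.5 M HCl (1.05 equiv), 0 °C, 5 min; dry (Na2SO4), evaporate below 10 °C, store as solid; aqueous phase + NaOH to recover the amine
Reagents that add atoms: none
Why: Two-phase acid–base salt metathesis protonates only the carboxylate and breaks no bond at C2; short, cold contact keeps ring opening, the only racemisation path, slow.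

**Compound list**
1 | 5-heptylbenzene-1,3-diol (5-heptylresorcinol) | CCCCCCCc1cc(O)cc(O)c1 | starting material
2 | N-[(2-heptyl-4,6-dihydroxyphenyl)methylidene]-N-methylmethanaminium chloride | CCCCCCCc1cc(O)cc(O)c1C=[N+](C)C.[Cl-] | intermediate
3 | 2-heptyl-4,6-dihydroxybenzaldehyde | CCCCCCCc1cc(O)cc(O)c1C=O | intermediate
4 | 2,4-dihydroxy-6-methylbenzoic acid (orsellinic acid) | Cc1cc(O)cc(O)c1C(=O)O | starting material
5 | benzyl 2,4-bis(benzyloxy)-6-methylbenzoate | Cc1cc(OCc2ccccc2)cc(OCc2ccccc2)c1C(=O)OCc1ccccc1 | intermediate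
6 | benzyl 2,4-bis(benzyloxy)-6-(lithiomethyl)benzoate | [Li]Cc1cc(OCc2ccccc2)cc(OCc2ccccc2)c1C(=O)OCc1ccccc1 | intermediate
7 | lithium 2-[2-(benzyloxycarbonyl)-3,5-bis(benzyloxy)phenyl]-1-methoxyethen-1-olate | COC(O[Li])=Cc1cc(OCc2ccccc2)cc(OCc2ccccc2)c1C(=O)OCc1ccccc1 | intermediate
8 | benzyl 2,4-bis(benzyloxy)-6-(2-methoxy-2-oxoethyl)benzoate | COC(=O)Cc1cc(OCc2ccccc2)cc(OCc2ccccc2)c1C(=O)OCc1ccccc1 | intermediate
9 | benzyl 2,4-bis(benzyloxy)-6-{3-[dimethyl(oxo)-λ6-sulfanylidene]-2-oxopropyl}benzoate | CS(C)(=O)=CC(=O)Cc1cc(OCc2ccccc2)cc(OCc2ccccc2)c1C(=O)OCc1ccccc1 | intermediate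
10 | benzyl 2,4-bis(benzyloxy)-6-[4-(2-heptyl-4,6-dihydroxyphenyl)-2,4-dioxobutyl]benzoate | CCCCCCCc1cc(O)cc(O)c1C(=O)CC(=O)Cc1cc(OCc2ccccc2)cc(OCc2ccccc2)c1C(=O)OCc1ccccc1 | intermediate
11 | rac-benzyl 2,4-bis(benzyloxy)-6-[(5-heptyl-2,7-dihydroxy-4-oxo-3,4-dihydro-2H-chromen-2-yl)methyl]benzoate | CCCCCCCc1cc(O)cc2c1C(=O)CC(O)(Cc1cc(OCc3ccccc3)cc(OCc3ccccc3)c1C(=O)OCc1ccccc1)O2 | intermediate
12 | rac-2-[(5-heptyl-2,7-dihydroxy-4-oxo-3,4-dihydro-2H-chromen-2-yl)methyl]-4,6-dihydroxybenzoic acid | CCCCCCCc1cc(O)cc2c1C(=O)CC(O)(Cc1cc(O)cc(O)c1C(=O)O)O2 | intermediate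
13 | N,N-dimethyl-1-phenylethan-1-aminium 2-{[(2R)-5-heptyl-2,7-dihydroxy-4-oxo-3,4-dihydro-2H-chromen-2-yl]methyl}-4,6-dihydroxybenzoate (hand of the amine not drawn, here or in step 6) | CCCCCCCc1cc(O)cc2c1C(=O)C[C@@](O)(Cc1cc(O)cc(O)c1C(=O)[O-])O2.CC([NH+](C)C)c1ccccc1 | intermediate
14 | 2-{[(2R)-5-heptyl-2,7-dihydroxy-4-oxo-3,4-dihydro-2H-chromen-2-yl]methyl}-4,6-dihydroxybenzoic acid (CNP0232458.1) | CCCCCCCc1cc(O)cc2c1C(=O)C[C@@](O)(Cc1cc(O)cc(O)c1C(=O)O)O2 | target

**Totals**
Total step count: 7. Longest linear sequence: 6 steps (4 → 5 → 8 → 9 → 11 → 13 → 14; steps 2–7).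

**Three steps most likely to fail**

Step 5. The aldehyde is di-ortho-substituted and carries two free phenols, and the product can dehydrate to the chromone. The fallback keeps the reversed polarity but moves it to C2: a C2-metalated chromone (masked acyl anion, also a β-acylvinyl anion, so a homoenolate equivalent of the C4 ketone) is joined to an electrophilic benzyl bromide. It sets out from 1 and 5 and comes back at 12.
- Friedel–Crafts acetylation of 1 (AcOH, BF3·OEt2, 90 °C) gives 1-(2-heptyl-4,6-dihydroxyphenyl)ethan-1-one F1.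
- Benzylation of the non-chelated hydroxyl (BnBr, KHCO3, MeCN) gives 1-[4-(benzyloxy)-2-heptyl-6-hydroxyphenyl]ethan-1-one F2.
- Me2NCH(OMe)2 gives (E)-1-[4-(benzyloxy)-2-heptyl-6-hydroxyphenyl]-3-(dimethylamino)prop-2-en-1-one F3, which closes with aqueous HCl to 7-(benzyloxy)-5-heptyl-4H-chromen-4-one F4.
- Separately, the benzylic organolithium 6 made from 5 is added inversely to BrCCl2CCl2Br to give benzyl 2,4-bis(benzyloxy)-6-(bromomethyl)benzoate F5.
- F4 is zincated at the acidic C2–H with TMPZnCl·LiCl (THF, 25 °C; no MgCl2 or BF3, which I expect to steer metalation to C3) to give [7-(benzyloxy)-5-heptyl-4-oxo-4H-chromen-2-yl]zinc chloride F6.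
- Negishi coupling of F6 with F5 (Pd(PPh3)4 cat.) gives benzyl 2,4-bis(benzyloxy)-6-{[7-(benzyloxy)-5-heptyl-4-oxo-4H-chromen-2-yl]methyl}benzoate F7.
- Hydrogenolysis (H2, 10% Pd/C, EtOAc, stopped after four equivalents) gives 2-[(5-heptyl-7-hydroxy-4-oxo-4H-chromen-2-yl)methyl]-4,6-dihydroxybenzoic acid F8.
- Ring opening with 1 M NaOH at 20 °C, then acidification to pH 4 at 0 °C, hydrates C2 and gives racemic 12, which enters the amine crystallization of step 6.

Step 6. The salt may not crystallise, or may crystallise as a mixture of diastereomers. The fallback replaces dynamic crystallization by a configurationally stable derivative; it sets out from 11 and comes back at 14.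
- Mild ketalization (BnOH, PPTS cat., 4 Å MS, CH2Cl2, 0 °C) gives rac-benzyl 2,4-bis(benzyloxy)-6-{[2-(benzyloxy)-5-heptyl-7-hydroxy-4-oxo-3,4-dihydro-2H-chromen-2-yl]methyl}benzoate F9.
- Preparative chiral SFC separates the (2R)-2-O-benzyl ketal F10 from the (2S)-2-O-benzyl ketal F11; F11 is re-racemised with PPTS/BnOH and recycled.
- Hydrogenolysis of F10 (H2, 10% Pd/C, EtOAc, 0 °C) removes all four benzyl groups without breaking either C2–O bond and gives 14 directly.

Step 4. The basic ylide may only enolise the acidic arylacetate or react elsewhere. The fallback swaps the carbene precursor for an α-diazoketone made without base; it sets out from 8 and comes back at 11.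
- LiOH (1.1 equiv, THF/H2O, 0 °C) cleaves only the unhindered methyl ester to give [2-(benzyloxycarbonyl)-3,5-bis(benzyloxy)phenyl]acetic acid F12.
- 1-Chloro-N,N,2-trimethylprop-1-en-1-amine (CH2Cl2, 0 °C) gives benzyl 2,4-bis(benzyloxy)-6-(2-chloro-2-oxoethyl)benzoate F13.
- TMSCHN2 (MeCN/THF, 0 °C) gives benzyl 2,4-bis(benzyloxy)-6-(3-diazo-2-oxopropyl)benzoate F14.
- F14 is used in place of 9 under the conditions of step 5 (N2 leaves instead of DMSO) and gives 11 through 10.

**Further compounds**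
F1 | step 5 | 1-(2-heptyl-4,6-dihydroxyphenyl)ethan-1-one | CCCCCCCc1cc(O)cc(O)c1C(C)=O
F2 | step 5 | 1-[4-(benzyloxy)-2-heptyl-6-hydroxyphenyl]ethan-1-one | CCCCCCCc1cc(OCc2ccccc2)cc(O)c1C(C)=O
F3 | step 5 | (E)-1-[4-(benzyloxy)-2-heptyl-6-hydroxyphenyl]-3-(dimethylamino)prop-2-en-1-one | CCCCCCCc1cc(OCc2ccccc2)cc(O)c1C(=O)/C=C/N(C)C
F4 | step 5 | 7-(benzyloxy)-5-heptyl-4H-chromen-4-one | CCCCCCCc1cc(OCc2ccccc2)cc2occc(=O)c12
F5 | step 5 | benzyl 2,4-bis(benzyloxy)-6-(bromomethyl)benzoate | BrCc1cc(OCc2ccccc2)cc(OCc2ccccc2)c1C(=O)OCc1ccccc1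
F6 | step 5 | [7-(benzyloxy)-5-heptyl-4-oxo-4H-chromen-2-yl]zinc chloride | CCCCCCCc1cc(OCc2ccccc2)cc2oc([Zn]Cl)cc(=O)c12
F7 | step 5 | benzyl 2,4-bis(benzyloxy)-6-{[7-(benzyloxy)-5-heptyl-4-oxo-4H-chromen-2-yl]methyl}benzoate | CCCCCCCc1cc(OCc2ccccc2)cc2oc(Cc3cc(OCc4ccccc4)cc(OCc4ccccc4)c3C(=O)OCc3ccccc3)cc(=O)c12
F8 | step 5 | 2-[(5-heptyl-7-hydroxy-4-oxo-4H-chromen-2-yl)methyl]-4,6-dihydroxybenzoic acid | CCCCCCCc1cc(O)cc2oc(Cc3cc(O)cc(O)c3C(=O)O)cc(=O)c12
F9 | step 6 | rac-benzyl 2,4-bis(benzyloxy)-6-{[2-(benzyloxy)-5-heptyl-7-hydroxy-4-oxo-3,4-dihydro-2H-chromen-2-yl]methyl}benzoate | CCCCCCCc1cc(O)cc2c1C(=O)CC(OCc1ccccc1)(Cc1cc(OCc3ccccc3)cc(OCc3ccccc3)c1C(=O)OCc1ccccc1)O2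
F10 | step 6 | benzyl 2,4-bis(benzyloxy)-6-{[(2R)-2-(benzyloxy)-5-heptyl-7-hydroxy-4-oxo-3,4-dihydro-2H-chromen-2-yl]methyl}benzoate | CCCCCCCc1cc(O)cc2c1C(=O)C[C@@](OCc1ccccc1)(Cc1cc(OCc3ccccc3)cc(OCc3ccccc3)c1C(=O)OCc1ccccc1)O2
F11 | step 6 | benzyl 2,4-bis(benzyloxy)-6-{[(2S)-2-(benzyloxy)-5-heptyl-7-hydroxy-4-oxo-3,4-dihydro-2H-chromen-2-yl]methyl}benzoate | CCCCCCCc1cc(O)cc2c1C(=O)C[C@](OCc1ccccc1)(Cc1cc(OCc3ccccc3)cc(OCc3ccccc3)c1C(=O)OCc1ccccc1)O2
F12 | step 4 | [2-(benzyloxycarbonyl)-3,5-bis(benzyloxy)phenyl]acetic acid | OC(=O)Cc1cc(OCc2ccccc2)cc(OCc2ccccc2)c1C(=O)OCc1ccccc1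
F13 | step 4 | benzyl 2,4-bis(benzyloxy)-6-(2-chloro-2-oxoethyl)benzoate | ClC(=O)Cc1cc(OCc2ccccc2)cc(OCc2ccccc2)c1C(=O)OCc1ccccc1
F14 | step 4 | benzyl 2,4-bis(benzyloxy)-6-(3-diazo-2-oxopropyl)benzoate | [N-]=[N+]=CC(=O)Cc1cc(OCc2ccccc2)cc(OCc2ccccc2)c1C(=O)OCc1ccccc1
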